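**Plan**

1. Retrosynthesis (isochromene numbering C1, O2, C3, C4, C4a, C5–C8, C8a): the C8–O orsellinate ester is cut last; then, in one operation, the pyran bond C3–C4 and the ring-fusion bond C4a–C8a; then C5–C6 (ynone from a Weinreb amide), which leaves the acyclic diol ester 1.
2. Enabling feature: O2–C3=C4–C4a=C5–C6=O is the cyclic enol ether of a vinylogous 1,3-diketone, so C3–C4 is an acyl transfer from O2 to the γ-carbon of a 3-methylcyclohexenone. C8a lies between the oxygen-bearing C1 and C8, so it can be joined to the enone β-carbon C4a only as a radical (an anion there would eliminate).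
3. Forward order: chain 9 is built linearly; the carbocycle closes first (C8a radical onto C4a), the pyran second (C4 onto the crotonate carbonyl C3, then loss of water), both in one flask; desilylation, esterification at O8 and phenol deprotection follow.
4. Stereochemistry: C7 and C8 are carried unchanged from the (2S,3R)-diol 1; the carbinol centre that becomes C8a is erased at the radical stage and reset by the C7/C8 substituents during ring closure.

Key step: step 7

Remark: 1 is taken as a purchasable building block (syn-dihydroxylation product of the (E)-α-methyl enoate of D-glyceraldehyde acetonide); its threo C2/C3 diol is the trans C7/C8 pair of the target.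

Step 1
Reactants: 1 ethyl (2S,3R)-3-[(4R)-2,2-dimethyl-1,3-dioxolan-4-yl]-2,3-dihydroxy-2-methylpropanoate
Product: 2 (2S,3R)-3-[(4R)-2,2-dimethyl-1,3-dioxolan-4-yl]-2,3-dihydroxy-N-methoxy-N,2-dimethylpropanamide
Conditions: MeNH(OMe)·HCl, i-PrMgCl (excess), THF, −20 to 0 °C
Reagents that add atoms: N,O-dimethylhydroxylamine hydrochloride, CNOC.Cl
Why: Aminolysis of the α-hydroxy ester by the chloromagnesium amide made in the flask should give the Weinreb amide (Weinreb amide formation) without touching C2 or C3.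

Step 2
Reactants: 2 (2S,3R)-3-[(4R)-2,2-dimethyl-1,3-dioxolan-4-yl]-2,3-dihydroxy-N-methoxy-N,2-dimethylpropanamide
Product: 3 (2S,3R)-2,3-bis[(tert-butyldimethylsilyl)oxy]-3-[(4R)-2,2-dimethyl-1,3-dioxolan-4-yl]-N-methoxy-N,2-dimethylpropanamide
Conditions: TBSOTf, 2,6-lutidine, CH2Cl2, 0 °C to rt
Reagents that add atoms: tert-butyldimethylsilyl trifluoromethanesulfonate, CC(C)(C)[Si](C)(C)OS(=O)(=O)C(F)(F)F
Why: The silyl triflate should silylate the secondary and the hindered tertiary hydroxyl alike (silyl ether protection), which keeps both oxygens from adding to the later ynone and supplies the two bulky groups that steer the ring closure in step 7.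

Step 3
Reactants: 3 (2S,3R)-2,3-bis[(tert-butyldimethylsilyl)oxy]-3-[(4R)-2,2-dimethyl-1,3-dioxolan-4-yl]-N-methoxy-N,2-dimethylpropanamide; 4 prop-1-ynylmagnesium bromide (CH3C≡CMgBr)
Product: 5 (5S,6R)-5,6-bis[(tert-butyldimethylsilyl)oxy]-6-[(4R)-2,2-dimethyl-1,3-dioxolan-4-yl]-5-methylhex-2-yn-4-one
Conditions: THF, 0 °C to rt; aq. NH4Cl
Reagents that add atoms: none
Why: The alkynyl Grignard reagent should add only once because the chelated tetrahedral adduct collapses only on work-up (Weinreb ketone synthesis).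

Step 4
Reactants: 5 (5S,6R)-5,6-bis[(tert-butyldimethylsilyl)oxy]-6-[(4R)-2,2-dimethyl-1,3-dioxolan-4-yl]-5-methylhex-2-yn-4-one
Product: 6 (5S,6R,7R)-5,6-bis[(tert-butyldimethylsilyl)oxy]-7,8-dihydroxy-5-methyloct-2-yn-4-one
Conditions: AcOH–H2O (4:1), 40 °C
Reagents that add atoms: none
Why: Mild aqueous acid should hydrolyse the terminal isopropylidene acetal while the hindered silyl ethers and the ynone persist (acetal hydrolysis).

Step 5
Reactants: 6 (5S,6R,7R)-5,6-bis[(tert-butyldimethylsilyl)oxy]-7,8-dihydroxy-5-methyloct-2-yn-4-one; 7 (E)-but-2-enoic anhydride (crotonic anhydride)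
Product: 8 (2R,3R,4S)-3,4-bis[(tert-butyldimethylsilyl)oxy]-2-hydroxy-4-methyl-5-oxooct-6-yn-1-yl (2E)-but-2-enoate
Conditions: 2,4,6-collidine, DMAP (cat.), CH2Cl2, −40 °C
Reagents that add atoms: none
Why: The primary hydroxyl should be acylated much faster than the secondary one next to the silyloxy-bearing carbon (regioselective esterification), which puts O2–C3 and the (E)-propenyl group in place.

Step 6
Reactants: 8 (2R,3R,4S)-3,4-bis[(tert-butyldimethylsilyl)oxy]-2-hydroxy-4-methyl-5-oxooct-6-yn-1-yl (2E)-but-2-enoate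
Product: 9 (2R,3R,4S)-3,4-bis[(tert-butyldimethylsilyl)oxy]-4-methyl-5-oxo-2-[(phenoxycarbonothioyl)oxy]oct-6-yn-1-yl (2E)-but-2-enoate
Conditions: PhOC(S)Cl, pyridine, CH2Cl2, 0 °C to rt
Reagents that add atoms: O-phenyl chlorothionoformate, S=C(Cl)Oc1ccccc1
Why: The remaining secondary hydroxyl should be converted into its O-phenyl thionocarbonate (thioacylation), the radical precursor of the Barton–McCombie type.

Step 7
Reactants: 9 (2R,3R,4S)-3,4-bis[(tert-butyldimethylsilyl)oxy]-4-methyl-5-oxo-2-[(phenoxycarbonothioyl)oxy]oct-6-yn-1-yl (2E)-but-2-enoate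
Product: 12 (7S,8R,8aS)-7,8-bis[(tert-butyldimethylsilyl)oxy]-7-methyl-3-[(1E)-prop-1-en-1-yl]-8,8a-dihydro-1H-isochromen-6(7H)-one, via cyclohexenone 10 (not isolated), via lactol 11 (not isolated)
Conditions: (Me3Si)3SiH (slow addition), AIBN, PhMe (0.005 M), 85 °C; then LiN(SiMe3)2, THF, −78 to 0 °C; then p-TsOH·H2O, rt
Reagents that add atoms: none
Why: The silyl radical attacks the thionocarbonate sulfur and the C8a–O bond breaks (Barton–McCombie type) to a secondary radical at C8a, which adds to the ynone β-carbon C4a; hydrogen transfer from the silane gives 3-methylcyclohexenone 10, whose C4 methyl group is then deprotonated by LiN(SiMe3)2 (C7 is quaternary, so no α′-enolate can form), and the dienolate attacks the crotonate carbonyl C3 through C4 to give lactol 11, which loses water under acid to the dienol ether. The closest known reaction types are deoxygenative radical cyclisations of carbohydrate thionocarbonates onto conjugated acceptors, the endo ring closure of 4-oxohex-5-enyl radicals, and the Baker–Venkataraman acyl transfer followed by acid cyclodehydration used for chromones, here in vinylogous form. The carbocycle closes 6-endo-dig, since attack at the ynone α-carbon (5-exo) would give an unstabilised vinyl radical, and the pyran closes 6-exo-trig at the ester carbonyl. C8a is set in the radical closure by the substrate: in the half-chair transition state the two bulky silyloxy groups on C7 and C8 stay anti (trans-diaxial), the C7 methyl and the C1 arm of the planar radical carbon lie pseudo-equatorial, so C1 ends cis to O8, whereas the C8a epimer would need a syn-diaxial contact between C1 and O7; the same isomer should be the thermodynamic one, and C8a, γ to the ketone, can settle to it in the acid stage. The step needs ring closure to outrun hydrogen transfer, secured by slow silane addition at high dilution and by the activated ynone, and acylation through C4 and not C5, favoured because C4 attack gives an unstrained fused lactol whereas C5 attack would need a bridged 2-oxabicyclo[3.3.1]nonene.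

Step 8
Reactants: 12 (7S,8R,8aS)-7,8-bis[(tert-butyldimethylsilyl)oxy]-7-methyl-3-[(1E)-prop-1-en-1-yl]-8,8a-dihydro-1H-isochromen-6(7H)-one
Product: 13 (7S,8R,8aS)-7,8-dihydroxy-7-methyl-3-[(1E)-prop-1-en-1-yl]-8,8a-dihydro-1H-isochromen-6(7H)-one
Conditions: HF·pyridine, THF–pyridine, 0 °C to rt
Reagents that add atoms: none
Why: Fluoride cleavage of both silyl ethers under weakly acidic conditions (desilylation) avoids base, to which the C8a–H, γ to the dienone carbonyl, is sensitive.

Step 9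
Reactants: 14 2,4-dihydroxy-6-methylbenzoic acid (orsellinic acid)
Product: 15 tert-butyldimethylsilyl 2,4-bis[(tert-butyldimethylsilyl)oxy]-6-methylbenzoate
Conditions: TBSCl, imidazole, DMF, rt
Reagents that add atoms: tert-butyldimethylsilyl chloride, CC(C)(C)[Si](C)(C)Cl
Why: All three acidic hydroxyls should be silylated (silyl ether and silyl ester formation), the silyl ester serving as a masked acid chloride.

Step 10
Reactants: 15 tert-butyldimethylsilyl 2,4-bis[(tert-butyldimethylsilyl)oxy]-6-methylbenzoate; 13 (7S,8R,8aS)-7,8-dihydroxy-7-methyl-3-[(1E)-prop-1-en-1-yl]-8,8a-dihydro-1H-isochromen-6(7H)-one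
Product: 17 (7S,8R,8aS)-7-hydroxy-7-methyl-6-oxo-3-[(1E)-prop-1-en-1-yl]-6,7,8,8a-tetrahydro-1H-isochromen-8-yl 2,4-bis[(tert-butyldimethylsilyl)oxy]-6-methylbenzoate, via acid chloride 16 (not isolated)
Conditions: 15, (COCl)2, DMF (cat.), CH2Cl2, 0 °C to rt; then 13, Et3N, DMAP (cat.), CH2Cl2, 0 °C
Reagents that add atoms: none
Why: Oxalyl chloride with catalytic DMF should turn the silyl ester directly into the aroyl chloride, which acylates the secondary C8 hydroxyl in preference to the tertiary C7 hydroxyl (acyl chloride esterification), with retention at C8 because no C–O bond there is broken.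

Step 11
Reactants: 17 (7S,8R,8aS)-7-hydroxy-7-methyl-6-oxo-3-[(1E)-prop-1-en-1-yl]-6,7,8,8a-tetrahydro-1H-isochromen-8-yl 2,4-bis[(tert-butyldimethylsilyl)oxy]-6-methylbenzoate
Product: 18 (7S,8R,8aS)-7-hydroxy-7-methyl-6-oxo-3-[(1E)-prop-1-en-1-yl]-6,7,8,8a-tetrahydro-1H-isochromen-8-yl 2,4-dihydroxy-6-methylbenzoate
Conditions: Bu4NF, AcOH, THF, 0 °C
Reagents that add atoms: none
Why: Acetic acid-buffered fluoride should cleave the two aryl silyl ethers (desilylation) without ester migration or enol ether cleavage and give the target.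

**Compound list**

1 | ethyl (2S,3R)-3-[(4R)-2,2-dimethyl-1,3-dioxolan-4-yl]-2,3-dihydroxy-2-methylpropanoate | CCOC(=O)[C@@](C)(O)[C@H](O)[C@H]1COC(C)(C)O1 | starting material
2 | (2S,3R)-3-[(4R)-2,2-dimethyl-1,3-dioxolan-4-yl]-2,3-dihydroxy-N-methoxy-N,2-dimethylpropanamide | CON(C)C(=O)[C@@](C)(O)[C@H](O)[C@H]1COC(C)(C)O1 | intermediate
3 | (2S,3R)-2,3-bis[(tert-butyldimethylsilyl)oxy]-3-[(4R)-2,2-dimethyl-1,3-dioxolan-4-yl]-N-methoxy-N,2-dimethylpropanamide | CON(C)C(=O)[C@@](C)(O[Si](C)(C)C(C)(C)C)[C@H](O[Si](C)(C)C(C)(C)C)[C@H]1COC(C)(C)O1 | intermediate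
4 | prop-1-ynylmagnesium bromide | CC#C[Mg]Br | starting material
5 | (5S,6R)-5,6-bis[(tert-butyldimethylsilyl)oxy]-6-[(4R)-2,2-dimethyl-1,3-dioxolan-4-yl]-5-methylhex-2-yn-4-one | CC#CC(=O)[C@@](C)(O[Si](C)(C)C(C)(C)C)[C@H](O[Si](C)(C)C(C)(C)C)[C@H]1COC(C)(C)O1 | intermediate
6 | (5S,6R,7R)-5,6-bis[(tert-butyldimethylsilyl)oxy]-7,8-dihydroxy-5-methyloct-2-yn-4-one | CC#CC(=O)[C@@](C)(O[Si](C)(C)C(C)(C)C)[C@H](O[Si](C)(C)C(C)(C)C)[C@@H](CO)O | intermediate
7 | (E)-but-2-enoic anhydride | C/C=C/C(=O)OC(=O)/C=C/C | starting material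
8 | (2R,3R,4S)-3,4-bis[(tert-butyldimethylsilyl)oxy]-2-hydroxy-4-methyl-5-oxooct-6-yn-1-yl (2E)-but-2-enoate | CC#CC(=O)[C@@](C)(O[Si](C)(C)C(C)(C)C)[C@H](O[Si](C)(C)C(C)(C)C)[C@@H](COC(=O)/C=C/C)O | intermediate
9 | (2R,3R,4S)-3,4-bis[(tert-butyldimethylsilyl)oxy]-4-methyl-5-oxo-2-[(phenoxycarbonothioyl)oxy]oct-6-yn-1-yl (2E)-but-2-enoate | CC#CC(=O)[C@@](C)(O[Si](C)(C)C(C)(C)C)[C@H](O[Si](C)(C)C(C)(C)C)[C@@H](COC(=O)/C=C/C)OC(=S)Oc1ccccc1 | intermediate
10 | [(1S,5S,6R)-5,6-bis[(tert-butyldimethylsilyl)oxy]-2,5-dimethyl-4-oxocyclohex-2-en-1-yl]methyl (2E)-but-2-enoate | CC1=CC(=O)[C@@](C)(O[Si](C)(C)C(C)(C)C)[C@H](O[Si](C)(C)C(C)(C)C)[C@@H]1COC(=O)/C=C/C | intermediate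
11 | (7S,8R,8aS)-7,8-bis[(tert-butyldimethylsilyl)oxy]-3-hydroxy-7-methyl-3-[(1E)-prop-1-en-1-yl]-3,4,8,8a-tetrahydro-1H-isochromen-6(7H)-one (both C3 epimers) | C/C=C/C1(O)CC2=CC(=O)[C@@](C)(O[Si](C)(C)C(C)(C)C)[C@H](O[Si](C)(C)C(C)(C)C)[C@@H]2CO1 | intermediate
12 | (7S,8R,8aS)-7,8-bis[(tert-butyldimethylsilyl)oxy]-7-methyl-3-[(1E)-prop-1-en-1-yl]-8,8a-dihydro-1H-isochromen-6(7H)-one | C/C=C/C1=CC2=CC(=O)[C@@](C)(O[Si](C)(C)C(C)(C)C)[C@H](O[Si](C)(C)C(C)(C)C)[C@@H]2CO1 | intermediate
13 | (7S,8R,8aS)-7,8-dihydroxy-7-methyl-3-[(1E)-prop-1-en-1-yl]-8,8a-dihydro-1H-isochromen-6(7H)-one | C/C=C/C1=CC2=CC(=O)[C@@](C)(O)[C@H](O)[C@@H]2CO1 | intermediate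
14 | 2,4-dihydroxy-6-methylbenzoic acid | Cc1cc(O)cc(O)c1C(=O)O | starting material
15 | tert-butyldimethylsilyl 2,4-bis[(tert-butyldimethylsilyl)oxy]-6-methylbenzoate | Cc1cc(O[Si](C)(C)C(C)(C)C)cc(O[Si](C)(C)C(C)(C)C)c1C(=O)O[Si](C)(C)C(C)(C)C | intermediate
16 | 2,4-bis[(tert-butyldimethylsilyl)oxy]-6-methylbenzoyl chloride | Cc1cc(O[Si](C)(C)C(C)(C)C)cc(O[Si](C)(C)C(C)(C)C)c1C(Cl)=O | intermediate
17 | (7S,8R,8aS)-7-hydroxy-7-methyl-6-oxo-3-[(1E)-prop-1-en-1-yl]-6,7,8,8a-tetrahydro-1H-isochromen-8-yl 2,4-bis[(tert-butyldimethylsilyl)oxy]-6-methylbenzoate | C/C=C/C1=CC2=CC(=O)[C@@](C)(O)[C@H](OC(=O)c3c(C)cc(O[Si](C)(C)C(C)(C)C)cc3O[Si](C)(C)C(C)(C)C)[C@@H]2CO1 | intermediate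
18 | (7S,8R,8aS)-7-hydroxy-7-methyl-6-oxo-3-[(1E)-prop-1-en-1-yl]-6,7,8,8a-tetrahydro-1H-isochromen-8-yl 2,4-dihydroxy-6-methylbenzoate | C/C=C/C1=CC2=CC(=O)[C@@](C)(O)[C@H](OC(=O)c3c(C)cc(O)cc3O)[C@@H]2CO1 | target

**Step count and risks**

Total step count: 11. Longest linear sequence: 10 steps (steps 1–8, 10, 11).

Steps most likely to fail:

1. Step 7. The dienolate may acylate through the ring carbon C5 (α) instead of the methyl carbon C4 (γ), so the acyl group would end on the wrong carbon and no pyran would form. The fallback sets out from 9 and comes back at 12. Only the radical stage is run and 10 is isolated. I2 and pyridine in CH2Cl2 then iodinate the enone α-carbon to give [(1S,5S,6R)-5,6-bis[(tert-butyldimethylsilyl)oxy]-3-iodo-2,5-dimethyl-4-oxocyclohex-2-en-1-yl]methyl (2E)-but-2-enoate F1, in which C5 is blocked. LiN(SiMe3)2 (THF, −78 to 0 °C) followed by p-TsOH·H2O should now force acyl transfer through C4 and give (7S,8R,8aS)-7,8-bis[(tert-butyldimethylsilyl)oxy]-5-iodo-7-methyl-3-[(1E)-prop-1-en-1-yl]-8,8a-dihydro-1H-isochromen-6(7H)-one F2. Radical hydrodeiodination with (Me3Si)3SiH and AIBN in PhMe at 80 °C returns 12.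

2. Step 10. Acylation of the crowded C8 hydroxyl by the hindered aroyl chloride may be slow, so that base-induced elimination of the C8 oxygen (C8a–H is γ to the dienone) or acylation at C7 takes over. The fallback sets out from 13 and 14 and comes back at 18. Acid 14 is condensed with acetone (TFAA, TFA) to 7-hydroxy-2,2,5-trimethyl-4H-1,3-benzodioxin-4-one F3. Irradiation of F3 (300 nm, CH2Cl2) in the presence of 13 releases acetone and a quinone ketene, which the C8 hydroxyl should trap under neutral conditions to give 18 directly, leaving out 15, 16 and 17.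

3. Step 3. The Weinreb amide, next to a quaternary silyloxy carbon, may fail to take up the Grignard reagent or lose its N-methoxy group instead. The fallback sets out from 3 and comes back at 5. i-Bu2AlH (CH2Cl2, −78 °C) reduces 3 to (2S,3R)-2,3-bis[(tert-butyldimethylsilyl)oxy]-3-[(4R)-2,2-dimethyl-1,3-dioxolan-4-yl]-2-methylpropanal F4. Reagent 4 adds to the less hindered aldehyde to give (5R,6R)-5,6-bis[(tert-butyldimethylsilyl)oxy]-6-[(4R)-2,2-dimethyl-1,3-dioxolan-4-yl]-5-methylhex-2-yn-4-ol F5 (both C4 epimers), and Dess–Martin periodinane oxidises F5 to 5.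

Further compounds
F1 | step 7 | [(1S,5S,6R)-5,6-bis[(tert-butyldimethylsilyl)oxy]-3-iodo-2,5-dimethyl-4-oxocyclohex-2-en-1-yl]methyl (2E)-but-2-enoate | CC1=C(I)C(=O)[C@@](C)(O[Si](C)(C)C(C)(C)C)[C@H](O[Si](C)(C)C(C)(C)C)[C@@H]1COC(=O)/C=C/C
F2 | step 7 | (7S,8R,8aS)-7,8-bis[(tert-butyldimethylsilyl)oxy]-5-iodo-7-methyl-3-[(1E)-prop-1-en-1-yl]-8,8a-dihydro-1H-isochromen-6(7H)-one | C/C=C/C1=CC2=C(I)C(=O)[C@@](C)(O[Si](C)(C)C(C)(C)C)[C@H](O[Si](C)(C)C(C)(C)C)[C@@H]2CO1
F3 | step 10 | 7-hydroxy-2,2,5-trimethyl-4H-1,3-benzodioxin-4-one | Cc1cc(O)cc2OC(C)(C)OC(=O)c12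
F4 | step 3 | (2S,3R)-2,3-bis[(tert-butyldimethylsilyl)oxy]-3-[(4R)-2,2-dimethyl-1,3-dioxolan-4-yl]-2-methylpropanal | O=C[C@@](C)(O[Si](C)(C)C(C)(C)C)[C@H](O[Si](C)(C)C(C)(C)C)[C@H]1COC(C)(C)O1
F5 | step 3 | (5R,6R)-5,6-bis[(tert-butyldimethylsilyl)oxy]-6-[(4R)-2,2-dimethyl-1,3-dioxolan-4-yl]-5-methylhex-2-yn-4-ol (both C4 epimers) | CC#CC(O)[C@@](C)(O[Si](C)(C)C(C)(C)C)[C@H](O[Si](C)(C)C(C)(C)C)[C@H]1COC(C)(C)O1
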